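Left-handed product and left-handed substrate together should stay at half of what was charged, and in Wednesday's run they read 49.4% at 10.0 s and 51.0% at 90.0 s, so the left-handed substrate column can be read as the conversion of left-handed substrate.

- Wednesday's (time / s: left-handed product / %, left-handed substrate / %): 10.0: 4.8, 44.6; 12.0: 6.8, 44.0; 15.0: 6.6, 43.5; 25.0: 10.4, 39.4; 40.0: 13.9, 36.4; 60.0: 16.2, 33.3; 90.0: 20.1, 30.9

(each reading ± 0.5 percentage points)

| flask | left-handed substrate | right-handed substrate | reagent | free catalyst | impurity | remark |
|---|---|---|---|---|---|---|
| Wednesday's | 0.020 M | 0.020 M | 0.12 M | 0.18 mM | 19 µM | run made earlier |
| flask | 0.020 M | 0.020 M | 0.0600 M | 0.18 mM | 19 µM |  |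

1. factor on the rate of making left-handed product when 30% of the left-handed substrate and right-handed substrate together are converted if free catalyst is charged twice over
2. factor on the rate when 30% of the left-handed substrate and right-handed substrate together are converted if free catalyst is charged at 2.0 mM instead

- free catalyst is single-handed; left-handed substrate and right-handed substrate are mirror images of each other, charged as a racemate, each of them at the stated concentration
- the numbers in the tables scatter with a standard deviation of 0.5 percentage points
- what may be going on: free catalyst + impurity -> spent catalyst A; reagent + free catalyst + right-handed substrate -> free catalyst + right-handed product; reagent + free catalyst + left-handed substrate -> free catalyst + left-handed product; 2 free catalyst -> spent catalyst B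
- no earlier run changes the charge of free catalyst; that part of a forecast is a guess

I read Wednesday's left-handed substrate column from the top. The first 10.0 s take 5.4 percentage points, while the last 30.0 s take 2.4 points, so the pace falls about 6.75-fold. The substrate's own fall, from its charge to the last reading, is a factor of 1.62. The rest suggests that roughly 76.0% of the free catalyst goes between those two stretches of Wednesday's run, a reading above the 10.6% of the charge that the impurity can take. So I take free catalyst to be lost mainly in pairs, to spent catalyst B.

Pair loss goes with [free catalyst] squared and conversion with [free catalyst] once, so the loss per unit of conversion goes with [free catalyst] once. With substrates and reagent charged as in this flask, the surviving fraction of what the impurity leaves, at a given conversion, then doesn't depend on the starting amount, and [reagent] and [left-handed substrate] are the same there too. I assume the impurity acts early, so the rate at 30% conversion is first order in the working charge, the free catalyst charged minus the impurity charged, here 161 µM. Dividing working charges, I get 2.12 for the doubled charge and 12.3 for 2.0 mM.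

The forecast gives 2.12 and 12.3, “if the impurity titrates quickly”. The simulation gives 2.14 and 12.5.

    free catalyst + impurity → spent catalyst A (k = 1.18 × 10⁵ /M/min)
    reagent + free catalyst + right-handed substrate → free catalyst + right-handed product (k = 16700 /M²/min)
    reagent + free catalyst + left-handed substrate → free catalyst + left-handed product (k = 40700 /M²/min)
    2 free catalyst → spent catalyst B (k = 6780 /M/min)

By 1.50 min this flask reads impurity 0% of its own charge and spent catalyst A 10.6% of the catalyst charged, leaving the working charge of 161 µM to free catalyst and spent catalyst B, and both product-making steps run while free catalyst falls from 20.8% of the catalyst charged there to 2.65% at 15.0 min. At 11.7 min, where conversion in this flask reaches 30%, left-handed product forms at 1.41 × 10⁻⁴ M/min, which is 0.873 /min per working charge, and a flask charged at 2.0 mM, at the same conversion and by its simulated factor, stands at 0.886 /min per its own working charge.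

The runs were computed with made-up constants, noise included.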